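**Retrosynthetic overview**
1. Target 24 ⇐ Baeyer–Villiger ring expansion of cyclobutanone 23: the lactone oxygen goes in last, between C12 and the allylic C6.
2. 23 ⇐ ring-forming keteniminium–alkene (2+2) cycloaddition of open-chain amide 19: C12–C11 and C6–C7 in one step, closing the cyclobutane and the ten-membered carbocycle together and setting C6, C7 and C11.
3. Enabling feature: the γ-lactone ring O–C12(=O)–C11–C7–C6 is the one-oxygen homologue of a cyclobutanone whose four carbons split into a ketene unit C6=C12 and the Z-alkene C7=C11; C6 is allylic to C4=C5, so it is the acidic keteniminium α-carbon and later the migrating carbon.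
4. 19 ⇐ linear chain from 4-methylpent-3-enoic acid: C3 by allylboration, C1=C10 by cross-metathesis, C8–C9 by butynyl addition, C9/C10/C1 by one Sharpless kinetic resolution–epoxidation, Z-alkene by semihydrogenation.
5. Ring order: oxirane (step 7), then cyclobutane and cyclodecene together (step 10), then γ-lactone by ring expansion (step 11).

Key step: step 10

Remark: C-numbers in the explanations are germacrane numbers of the target (C12 lactone carbonyl, C13 lactone methyl, C14 on C10, C15 on C4); the names of open-chain intermediates use their own chain numbering; (−)-Ipc2B(allyl) is taken as the commercial solution.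

Step 1
Reactants: 1 4-methylpent-3-enoic acid; 2 pyrrolidine
Product: 4 4-methyl-1-(pyrrolidin-1-yl)pent-3-en-1-one, via acyl imidazole 3 (not isolated)
Conditions: CDI, CH2Cl2, 0 °C → rt; then 2, rt
Reagents that add atoms: none
Why: CDI amide coupling (acyl imidazole, then aminolysis) runs under neutral conditions, so the β,γ-double bond should not move into conjugation.

Step 2
Reactants: 4 4-methyl-1-(pyrrolidin-1-yl)pent-3-en-1-one
Product: 6 (E)-2-methyl-5-oxo-5-(pyrrolidin-1-yl)pent-2-enal, via allylic alcohol 5 (not isolated)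
Conditions: SeO2 (1.1 equiv), 1,4-dioxane–H2O, 80 °C
Reagents that add atoms: selenium dioxide (O=[Se]=O)
Why: Riley allylic oxidation (ene reaction, then [2,3]-shift) attacks the more substituted alkene terminus at the methyl trans to the chain and should carry it through alcohol 5 to the (E)-enal, leaving the amide methylene at the other terminus.

Step 3
Reactants: 6 (E)-2-methyl-5-oxo-5-(pyrrolidin-1-yl)pent-2-enal; 7 (−)-B-allyldiisopinocampheylborane
Product: 9 (3E,5S)-5-hydroxy-4-methyl-1-(pyrrolidin-1-yl)octa-3,7-dien-1-one, via borinate ester 8 (not isolated)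
Conditions: Et2O, −78 °C; then NaOH, 30% H2O2, 0 °C
Reagents that add atoms: none
Why: Brown allylboration through a chair Zimmerman–Traxler transition state; the (+)-α-pinene-derived reagent adds allyl to the Si face of the conjugated aldehyde, as it does with benzaldehyde, which sets C3 as S under reagent control.

Step 4
Reactants: 9 (3E,5S)-5-hydroxy-4-methyl-1-(pyrrolidin-1-yl)octa-3,7-dien-1-one
Product: 10 (3E,5S)-4-methyl-1-oxo-1-(pyrrolidin-1-yl)octa-3,7-dien-5-yl acetate
Conditions: Ac2O, pyridine, DMAP (cat.), CH2Cl2, 0 °C → rt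
Reagents that add atoms: acetic anhydride (CC(=O)OC(C)=O)
Why: DMAP-catalysed acylation installs the C3 acetate of the target and keeps this allylic hydroxyl from directing the later epoxidation.

Step 5
Reactants: 10 (3E,5S)-4-methyl-1-oxo-1-(pyrrolidin-1-yl)octa-3,7-dien-5-yl acetate; 11 methacrolein
Product: 12 (3E,5S,7E)-4,8-dimethyl-1,9-dioxo-1-(pyrrolidin-1-yl)nona-3,7-dien-5-yl acetate
Conditions: Grubbs 2nd-generation catalyst (5 mol%), 11 (5 equiv), CH2Cl2, 40 °C
Reagents that add atoms: none
Why: Olefin cross-metathesis of the terminal alkene with methacrolein should give the E-2-methyl-enal (the trisubstituted C4=C5 bond is inert), fixing the E-C1=C10 geometry that becomes the trans-oxirane.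

Step 6
Reactants: 12 (3E,5S,7E)-4,8-dimethyl-1,9-dioxo-1-(pyrrolidin-1-yl)nona-3,7-dien-5-yl acetate; 13 but-2-yne
Product: 16 (3E,5S,7E,9RS)-9-hydroxy-4,8-dimethyl-1-oxo-1-(pyrrolidin-1-yl)trideca-3,7-dien-11-yn-5-yl acetate, via but-2-ynyllithium 14 (not isolated), via allenyltitanium reagent 15 (not isolated)
Conditions: 13, s-BuLi, THF, −78 → 0 °C; ClTi(OiPr)3, −78 °C; then 12, −78 °C; aq NH4Cl
Reagents that add atoms: none
Why: SE2′ addition of the allenyltitanium reagent (propargyl/allenyl metal addition) should give the homopropargylic alcohol with the methyl-capped alkyne; the titanium reagent is non-basic and aldehyde-selective, and C9 forms as both epimers because it is resolved in step 7.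

Step 7
Reactants: 16 (3E,5S,7E,9RS)-9-hydroxy-4,8-dimethyl-1-oxo-1-(pyrrolidin-1-yl)trideca-3,7-dien-11-yn-5-yl acetate
Product: 17 (3E,5S,7S,8S,9S)-7,8-epoxy-9-hydroxy-4,8-dimethyl-1-oxo-1-(pyrrolidin-1-yl)tridec-3-en-11-yn-5-yl acetate
Conditions: Ti(OiPr)4 (10 mol%), L-(+)-DIPT (15 mol%), t-BuOOH (0.55 equiv), 4 Å MS, CH2Cl2, −20 °C, stopped near half conversion
Reagents that add atoms: tert-butyl hydroperoxide (CC(C)(C)OO)
Why: Sharpless asymmetric epoxidation in kinetic-resolution mode: with L-(+)-DIPT only the (9S)-epimer reacts fast, on the face that gives the erythro epoxy alcohol, so C9 is selected and C10 and C1 are set by the reagent, while the (9R)-epimer remains as allylic alcohol and the acetylated C3 oxygen cannot direct.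

Step 8
Reactants: 17 (3E,5S,7S,8S,9S)-7,8-epoxy-9-hydroxy-4,8-dimethyl-1-oxo-1-(pyrrolidin-1-yl)tridec-3-en-11-yn-5-yl acetate
Product: 18 (3E,5S,7S,8R,9S)-7,8-epoxy-4,8-dimethyl-1-oxo-1-(pyrrolidin-1-yl)tridec-3-en-11-yne-5,9-diyl diacetate
Conditions: Ac2O, pyridine, DMAP (cat.), CH2Cl2, 0 °C → rt
Reagents that add atoms: acetic anhydride (CC(=O)OC(C)=O)
Why: DMAP-catalysed acylation of the secondary alcohol installs the C9 acetate; the oxirane is stable to these basic conditions.

Step 9
Reactants: 18 (3E,5S,7S,8R,9S)-7,8-epoxy-4,8-dimethyl-1-oxo-1-(pyrrolidin-1-yl)tridec-3-en-11-yne-5,9-diyl diacetate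
Product: 19 (3E,5S,7S,8R,9S,11Z)-7,8-epoxy-4,8-dimethyl-1-oxo-1-(pyrrolidin-1-yl)trideca-3,11-diene-5,9-diyl diacetate
Conditions: H2 (1 atm), Lindlar catalyst, quinoline, EtOAc, rt
Reagents that add atoms: none
Why: Lindlar semihydrogenation (syn addition on poisoned Pd) should give the Z-alkene whose geometry becomes the cis relation of C8 and the C11 methyl; oxirane, acetates and the trisubstituted alkene are not reduced.

Step 10
Reactants: 19 (3E,5S,7S,8R,9S,11Z)-7,8-epoxy-4,8-dimethyl-1-oxo-1-(pyrrolidin-1-yl)trideca-3,11-diene-5,9-diyl diacetate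
Product: 23 ring-fused cyclobutanone (the target without its lactone ring oxygen: C12(=O) bonded to C6 and C11; 1S,3S,4E,6S,7S,9S,10R,11R), via O-triflyliminium triflate 20 (not isolated), via keteniminium triflate 21 (not isolated), via cyclobutaniminium triflate 22 (not isolated)
Conditions: Tf2O (1.1 equiv), 2,4,6-collidine (3 equiv), ClCH2CH2Cl (2 mM), −20 → 60 °C; then sat. aq NaHCO3, rt
Reagents that add atoms: water (O)
Why: Proposed new method: O-triflation of the amide and deprotonation at the doubly activated C6 give vinylketeniminium 21, whose electrophilic C12 is attacked by the less hindered, methyl-bearing alkene carbon C11 while the enamine carbon C6 closes onto C7 in a concerted but asynchronous (2+2) addition, so C12–C11 and C6–C7 form in one event. The closest known reactions are the intramolecular keteniminium–alkene cycloaddition to five- to seven-membered rings and the high-dilution macrocyclic dimerisation of ketenes; the new element is the ten-membered ring. The cyclobutane closes by (2+2) cycloaddition and the carbocycle closes through the same C6–C7 bond as a ten-membered ring (exo with respect to C7). C7 and C11 follow from suprafacial addition to the Z-alkene (C8 and the C11 methyl cis), C6 is epimerisable through the enamine of 22 and is expected to settle trans to C8, and the alkene face is expected to be set by a crown-like transition state with both acetoxy groups pseudo-equatorial and the trans-oxirane and E-C4=C5 bond acting as rigid turns. The step needs ring closure over oligomerisation (2 mM; keteniminium salts do not dimerise), the fused over the crossed mode (C12 to the less hindered C11) and survival of the oxirane (excess collidine, no free acid); the C4=C5 bond cannot compete because its E geometry forbids any small ring.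

Step 11
Reactants: 23 ring-fused cyclobutanone
Product: 24 (1S,3S,4E,6S,7S,9S,10R,11R)-3,9-diacetoxy-1,10-epoxy-11,13-dihydrogermacr-4-en-12,6-olide (target)
Conditions: 30% aq H2O2 (3 equiv), CF3CH2OH, 0 °C → rt
Reagents that add atoms: hydrogen peroxide (OO)
Why: Baeyer–Villiger oxidation: the strained cyclobutanone adds peroxide readily and the secondary allylic C6 should migrate in preference to the secondary alkyl C11, with retention, so oxygen enters the C12–C6 bond; H2O2 activated only by the fluorinated alcohol should leave the deactivated C4=C5 bond, the oxirane and the acetates alone.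

**Compound list**
1 | 4-methylpent-3-enoic acid | CC(C)=CCC(=O)O | starting material
2 | pyrrolidine | C1CCNC1 | starting material
3 | 1-(imidazol-1-yl)-4-methylpent-3-en-1-one | CC(C)=CCC(=O)n1ccnc1 | intermediate
4 | 4-methyl-1-(pyrrolidin-1-yl)pent-3-en-1-one | CC(C)=CCC(=O)N1CCCC1 | intermediate
5 | (E)-5-hydroxy-4-methyl-1-(pyrrolidin-1-yl)pent-3-en-1-one | OC/C(C)=C/CC(=O)N1CCCC1 | intermediate
6 | (E)-2-methyl-5-oxo-5-(pyrrolidin-1-yl)pent-2-enal | O=C/C(C)=C/CC(=O)N1CCCC1 | intermediate
7 | (−)-B-allyldiisopinocampheylborane, Ipc = (1R,2S,3R,5R) | C=CCB([C@@H]1C[C@@H]2C[C@H]([C@H]1C)C2(C)C)[C@@H]3C[C@@H]4C[C@H]([C@H]3C)C4(C)C | starting material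
8 | (3E,5S)-4-methyl-1-oxo-1-(pyrrolidin-1-yl)octa-3,7-dien-5-yl diisopinocampheylborinate | O=C(N1CCCC1)C/C=C(\C)[C@@H](OB([C@@H]2C[C@@H]3C[C@H]([C@H]2C)C3(C)C)[C@@H]4C[C@@H]5C[C@H]([C@H]4C)C5(C)C)CC=C | intermediate
9 | (3E,5S)-5-hydroxy-4-methyl-1-(pyrrolidin-1-yl)octa-3,7-dien-1-one | O=C(N1CCCC1)C/C=C(\C)[C@@H](O)CC=C | intermediate
10 | (3E,5S)-4-methyl-1-oxo-1-(pyrrolidin-1-yl)octa-3,7-dien-5-yl acetate | O=C(N1CCCC1)C/C=C(\C)[C@@H](OC(C)=O)CC=C | intermediate
11 | methacrolein | CC(=C)C=O | starting material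
12 | (3E,5S,7E)-4,8-dimethyl-1,9-dioxo-1-(pyrrolidin-1-yl)nona-3,7-dien-5-yl acetate | O=C(N1CCCC1)C/C=C(\C)[C@@H](OC(C)=O)C/C=C(\C)C=O | intermediate
13 | but-2-yne | CC#CC | starting material
14 | but-2-ynyllithium | [Li]CC#CC | intermediate
15 | (buta-2,3-dien-2-yl)tri(propan-2-yloxy)titanium | C=C=C(C)[Ti](OC(C)C)(OC(C)C)OC(C)C | intermediate
16 | (3E,5S,7E,9RS)-9-hydroxy-4,8-dimethyl-1-oxo-1-(pyrrolidin-1-yl)trideca-3,7-dien-11-yn-5-yl acetate | O=C(N1CCCC1)C/C=C(\C)[C@@H](OC(C)=O)C/C=C(\C)C(O)CC#CC | intermediate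
17 | (3E,5S,7S,8S,9S)-7,8-epoxy-9-hydroxy-4,8-dimethyl-1-oxo-1-(pyrrolidin-1-yl)tridec-3-en-11-yn-5-yl acetate | O=C(N1CCCC1)C/C=C(\C)[C@@H](OC(C)=O)C[C@@H]1O[C@@]1(C)[C@@H](O)CC#CC | intermediate
18 | (3E,5S,7S,8R,9S)-7,8-epoxy-4,8-dimethyl-1-oxo-1-(pyrrolidin-1-yl)tridec-3-en-11-yne-5,9-diyl diacetate | O=C(N1CCCC1)C/C=C(\C)[C@@H](OC(C)=O)C[C@@H]1O[C@@]1(C)[C@@H](OC(C)=O)CC#CC | intermediate
19 | (3E,5S,7S,8R,9S,11Z)-7,8-epoxy-4,8-dimethyl-1-oxo-1-(pyrrolidin-1-yl)trideca-3,11-diene-5,9-diyl diacetate | O=C(N1CCCC1)C/C=C(\C)[C@@H](OC(C)=O)C[C@@H]1O[C@@]1(C)[C@@H](OC(C)=O)C/C=C\C | intermediate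
20 | O-triflyliminium triflate of 19 | FC(F)(F)S(=O)(=O)OC(=[N+]1CCCC1)C/C=C(\C)[C@@H](OC(C)=O)C[C@@H]1O[C@@]1(C)[C@@H](OC(C)=O)C/C=C\C.[O-]S(=O)(=O)C(F)(F)F | intermediate
21 | vinylketeniminium triflate from 19 | C(=C=[N+]1CCCC1)/C=C(\C)[C@@H](OC(C)=O)C[C@@H]1O[C@@]1(C)[C@@H](OC(C)=O)C/C=C\C.[O-]S(=O)(=O)C(F)(F)F | intermediate
22 | cyclobutaniminium triflate (pyrrolidinium ylidene at C12 of 23) | CC(=O)O[C@H]1C[C@@H]2O[C@@]2(C)[C@@H](OC(C)=O)C[C@@H]2[C@@H](/C=C/1C)C(=[N+]3CCCC3)[C@@H]2C.[O-]S(=O)(=O)C(F)(F)F | intermediate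
23 | ring-fused cyclobutanone (C12(=O) bonded to C6 and C11; 1S,3S,4E,6S,7S,9S,10R,11R) | CC(=O)O[C@H]1C[C@@H]2O[C@@]2(C)[C@@H](OC(C)=O)C[C@@H]2[C@@H](/C=C/1C)C(=O)[C@@H]2C | intermediate
24 | (1S,3S,4E,6S,7S,9S,10R,11R)-3,9-diacetoxy-1,10-epoxy-11,13-dihydrogermacr-4-en-12,6-olide | CC(=O)O[C@H]1C[C@@H]2O[C@@]2(C)[C@@H](OC(C)=O)C[C@@H]2[C@@H](/C=C/1C)OC(=O)[C@@H]2C | target

Total step count: 11. Longest linear sequence: 11 steps (from acid 1).

**Steps most likely to fail**

1. Step 10 (Proposed new method). What may go wrong: oligomerisation outruns ring closure; the alkene adds in the crossed sense (C12 to C7); the wrong alkene face reacts; the oxirane is opened by collidinium triflate or is attacked across the ring by C4=C5.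

2. Step 11. What may go wrong: migration of C11 instead of C6, or attack of the peroxide on the oxirane or the C4=C5 bond. The fallback sets out from cyclobutanone 23 and returns at 24, replacing peroxide chemistry by a photochemical ring expansion. Irradiation of 23 (λ > 300 nm, MeCN–H2O) should cleave the more substituted, allyl-stabilised C12–C6 bond (Norrish type I); the acyl oxygen recombines with C6 with retention to an oxacarbene that water traps as lactol F1. Fétizon oxidation (Ag2CO3 on Celite, benzene, 80 °C) then gives 24.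

3. Step 2. What may go wrong: unselective allylic oxidation (attack at the doubly activated C6 methylene), over-oxidation to the acid, or migration of the alkene into conjugation with the amide. The fallback sets out from pyrrolidine 2 and methacrolein 11 and returns at enal 6, building the enal by cross-metathesis instead of C–H oxidation. Acylation of 2 with commercial but-3-enoyl chloride (Et3N, CH2Cl2, 0 °C) gives butenoyl amide F2, and cross-metathesis of F2 with 11 (Hoveyda–Grubbs II, CH2Cl2, 40 °C), the reaction type of step 5, should give (E)-6.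

**Further compounds**
F1 | step 11 | lactol (C12 hemiacetal of the target) | CC(=O)O[C@H]1C[C@@H]2O[C@@]2(C)[C@@H](OC(C)=O)C[C@@H]2[C@@H](/C=C/1C)OC(O)[C@@H]2C
F2 | step 2 | 1-(pyrrolidin-1-yl)but-3-en-1-one | C=CCC(=O)N1CCCC1
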